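Locants are those of the azulene core (C1–C3, C3a, C4–C8, C8a). The seven-membered ring is cut at C6–C7 and C8–C8a. The segment C6–C5–C4(O)–C3a–C8a, with its oxygen on the central carbon and the ring-fusion bond C3a–C8a, is read as a 1-siloxy-1-alkenylcyclopropane whose three-membered ring (C4, C3a, C8a) is fused to the future cyclopentane; C7–C8(=CH2) is one C=C of allene. A rhodium-catalysed (5+2) cycloaddition joins the two in one operation and delivers the hydroazulene with the exocyclic methylene and a C4 enol ether. The precursor, a 6-siloxy-6-alkenylbicyclo[3.1.0]hexane bearing the finished oxolane side chain, comes from (S)-linalool and (R)-2-allyloxirane; the trans ring fusion is set afterwards at the C4 ketone.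

Key step: step 10

Remark: (S)-(+)-linalool and (2R)-2-allyloxirane are taken as purchasable; the cycloaddition gives the cis ring fusion, so the trans fusion of the target has to be reached by equilibration (step 11).

Step 1
Reactants: 1 (S)-(+)-linalool
Product: 3 2-[(2R,5S)-5-ethenyl-5-methyloxolan-2-yl]propan-2-ol (cis-furanoid linalool oxide), via epoxylinalool 2 (not isolated)
Conditions: L-fructose-derived Shi ketone (30 mol%), KHSO5 (as 2KHSO5·KHSO4·K2SO4), K2CO3, MeCN/(MeO)2CH2/aq. Na2B4O7 buffer, 0 °C; then CSA (cat.), CH2Cl2, 0 °C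
Reagents that add atoms: potassium peroxymonosulfate (KHSO5), [K+].[O-]S(=O)(=O)OO
Why: Shi epoxidation attacks only the electron-rich trisubstituted alkene, the L-fructose-derived ketone being chosen to give the (6S)-epoxide, and acid-catalysed 5-exo opening by the tertiary hydroxyl with inversion at C6 then sets the (2R) oxolane centre next to the (5S) centre inherited from linalool.

Step 2
Reactants: 3 cis-furanoid linalool oxide
Product: 4 1-[(2S,5R)-5-(2-hydroxypropan-2-yl)-2-methyloxolan-2-yl]ethan-1-one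
Conditions: PdCl2(quinox) (quinox = 2-(4,5-dihydrooxazol-2-yl)quinoline, 5 mol%), AgSbF6 (12 mol%), aq. t-BuOOH, CH2Cl2, 0 °C→rt
Reagents that add atoms: tert-butyl hydroperoxide, CC(C)(C)OO
Why: Wacker oxidation with the quinoline–oxazoline palladium catalyst and t-BuOOH is Markovnikov-selective even beside an allylic ether oxygen and gives the methyl ketone, whose fully substituted α-carbon cannot epimerize.

Step 3
Reactants: 4 methyl ketone
Product: 5 1-[(2S,5R)-5-(2-hydroxypropan-2-yl)-2-methyloxolan-2-yl]ethenyl trifluoromethanesulfonate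
Conditions: KN(SiMe3)2 (2.2 equiv), THF, −78 °C; PhNTf2, −78→0 °C
Reagents that add atoms: N-phenylbis(trifluoromethanesulfonimide), O=S(=O)(N(c1ccccc1)S(=O)(=O)C(F)(F)F)C(F)(F)F
Why: The ketone can enolize only toward its methyl group, so sulfonylation of the potassium enolate (enol triflate formation) gives a single alkenyl triflate while the hindered tertiary alkoxide should stay untouched.

Step 4
Reactants: 5 alkenyl triflate; 6 (2R)-2-allyloxirane
Product: 8 2-[(2S,5R)-5-(2-hydroxypropan-2-yl)-2-methyloxolan-2-yl]-6-[(2R)-oxiran-2-yl]hex-1-en-3-one, via alkylborane 7 (not isolated)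
Conditions: 6, 9-BBN-H, THF, 0 °C→rt; then 5, Pd(PPh3)4 (5 mol%), K3PO4, CO (1 atm), THF/dioxane, 50 °C
Reagents that add atoms: carbon monoxide, [C-]#[O+]
Why: Anti-Markovnikov hydroboration of the terminal alkene followed by carbonylative Suzuki–Miyaura coupling of the B-alkyl borane with the alkenyl triflate assembles the cross-conjugated enone and leaves the epoxide and its stereocentre intact.

Step 5
Reactants: 8 enone
Product: 9 (3Z)-triethylsilyl dienol ether of 8
Conditions: LiN(SiMe3)2 (2.2 equiv), THF, −78 °C; Et3SiCl (1.1 equiv), −78 °C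
Reagents that add atoms: chlorotriethylsilane, CC[Si](Cl)(CC)CC
Why: Kinetic deprotonation at the only α-methylene and O-silylation of the lithium enolate (silyl enol ether formation) give the 2-siloxydiene, expected as the Z isomer, a geometry that only decides which substituent of the later sp2 carbon C4 is endo on the cyclopropane.

Step 6
Reactants: 9 silyl dienol ether
Product: 10 (1R,2R,5R,6R)-6-alkenyl-6-(triethylsilyloxy)bicyclo[3.1.0]hexan-2-ol (2-OH trans to the cyclopropane; siloxy endo; alkenyl exo)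
Conditions: lithium 2,2,6,6-tetramethylpiperidide (3 equiv), t-BuOMe, 0 °C→rt
Reagents that add atoms: none
Why: α-Lithiation of the terminal epoxide generates a lithium carbenoid that adds across the tethered enol ether (intramolecular cyclopropanation of an unsaturated terminal epoxide), and the epoxide stereocentre dictates the absolute configuration of both cyclopropane ring-fusion carbons through a chair-like transition state that leaves the new alkoxide trans to the cyclopropane.

Step 7
Reactants: 10 bicyclic alcohol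
Product: 11 (1S,5R,6R)-6-alkenyl-6-(triethylsilyloxy)bicyclo[3.1.0]hexan-2-one
Conditions: Dess–Martin periodinane, NaHCO3, CH2Cl2, 0 °C
Reagents that add atoms: none
Why: Dess–Martin oxidation under buffered, non-acidic conditions converts the cyclopropylcarbinol into the ketone without opening the siloxycyclopropane.

Step 8
Reactants: 11 bicyclic ketone
Product: 12 (1R,2S,5R,6R)-6-alkenyl-6-(triethylsilyloxy)bicyclo[3.1.0]hexan-2-ol (2-OH cis to the cyclopropane)
Conditions: LiBH(s-Bu)3, THF, −78 °C; aq. NH4Cl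
Reagents that add atoms: none
Why: Steric approach control sends the bulky hydride to the ketone face opposite the cyclopropane and its endo siloxy group, so that the new hydroxyl is cis to the cyclopropane, the arrangement that later disfavours the cis ring fusion.

Step 9
Reactants: 12 cis alcohol
Product: 13 bis(triethylsilyl) vinylcyclopropane
Conditions: Et3SiCl, imidazole, CH2Cl2, 0 °C
Reagents that add atoms: chlorotriethylsilane, CC[Si](Cl)(CC)CC
Why: Imidazole-mediated silylation protects the secondary alcohol selectively (the tertiary alcohol is too hindered) and places a bulky group beside the cyclopropane bond that must stay intact in the next step.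

Step 10
Reactants: 13 bis(triethylsilyl) vinylcyclopropane; 14 propa-1,2-diene (allene)
Product: 15 cis-fused (3S,3aR,8aR)-8-methylidene-3,4-bis(triethylsilyloxy)octahydroazulene bearing the oxolane at C5
Conditions: [Rh(CO)2Cl]2 (5 mol%), allene (3 equiv, fed slowly as a dilute solution), ClCH2CH2Cl, 60–80 °C
Reagents that add atoms: none
Why: Monovalent rhodium binds the alkenyl group and opens the cyclopropane bond between the siloxy carbon C4 and C8a to a σ,π-allyl rhodacycle, one C=C of allene inserts with its CH2 terminus bonding to C6, and C(sp2)–C(sp3) reductive elimination joins the central allene carbon C8 to C8a. The closest known reaction is the rhodium-catalysed intermolecular (5+2) cycloaddition of 1-siloxy-1-vinylcyclopropanes with alkynes and allenes. The seven-membered ring is closed by this two-bond cycloaddition, the second bond forming by reductive elimination from an eight-membered rhodacycle, and it emerges with the C8 exocyclic methylene and the C4=C5 enol ether in place. C8a keeps its configuration because the cyclopropane carbon passes to rhodium and on to C8 with retention, and C3a is not touched, so the ring fusion is cis at this stage. The step needs cleavage of the C4–C8a bond and not of C4–C3a, which the syn C3 silyloxy group should secure by crowding the C3a side, and it needs the allene CH2 and not the central carbon to bond to C6, which follows from insertion into the rhodium–allyl bond leaving an alkenyl–rhodium bond. A low stationary allene concentration is used to suppress oxidative coupling of two allenes on rhodium.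

Step 11
Reactants: 15 cycloadduct
Product: 17 trans-fused (3S,3aS,5S,8aR)-ketone, via cis-fused ketone 16 (not isolated)
Conditions: K2CO3, MeOH, 0 °C→rt
Reagents that add atoms: none
Why: Methanolysis of the enol silyl ether liberates the C4 ketone with protonation of C5 from the open face anti to the cyclopentane, and base equilibration through the C3a enolate should then relieve the cis-1,2 interaction between the C3 silyloxy group and C4 to give the trans-fused hydroazulenone with the oxolanyl group pseudo-equatorial.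

Step 12
Reactants: 17 trans-fused ketone
Product: 18 tertiary acetate of 17
Conditions: Ac2O, DMAP, Et3N, CH2Cl2, 40 °C
Reagents that add atoms: acetic anhydride, CC(=O)OC(C)=O
Why: DMAP-catalysed acetylation esterifies the only free hydroxyl, the tertiary carbinol of the side chain.

Step 13
Reactants: 18 keto acetate
Product: 19 (3S,3aR,4S,5R,8aR)-C4 alcohol
Conditions: LiBH(s-Bu)3, THF, −78→−20 °C; aq. NH4Cl
Reagents that add atoms: none
Why: Steric approach control directs the bulky hydride to the carbonyl face anti to the neighbouring fully substituted oxolane carbon on C5, which should set the C4 hydroxyl cis to the side chain.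

Step 14
Reactants: 19 C4 alcohol
Product: 20 C4 tert-butyldimethylsilyl ether
Conditions: t-BuMe2SiOTf, 2,6-lutidine, CH2Cl2, −78→0 °C
Reagents that add atoms: tert-butyldimethylsilyl trifluoromethanesulfonate, CC(C)(C)[Si](C)(C)OS(=O)(=O)C(F)(F)F
Why: The powerful silyl triflate silylates the hindered secondary C4 hydroxyl and gives a silyl ether that is orthogonal to the triethylsilyl ether on C3.

Step 15
Reactants: 20 bis-silyl ether
Product: 21 C3 alcohol
Conditions: PPTS, MeOH/CH2Cl2, 0 °C
Reagents that add atoms: none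
Why: Mild acid-catalysed methanolysis removes the secondary triethylsilyl ether selectively in the presence of the much more robust tert-butyldimethylsilyl ether.

Step 16
Reactants: 21 C3 alcohol
Product: 22 (3aR,4R,5R,8aR)-cyclopentanone
Conditions: Dess–Martin periodinane, NaHCO3, CH2Cl2, 0 °C
Reagents that add atoms: none
Why: Dess–Martin oxidation under buffered conditions gives the cyclopentanone without epimerizing C3a or eliminating the β-silyloxy group.

Step 17
Reactants: 22 cyclopentanone
Product: 23 C3 enol triflate (C2=C3)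
Conditions: KN(SiMe3)2 (1.05 equiv), THF, −78 °C; PhNTf2, −78 °C
Reagents that add atoms: N-phenylbis(trifluoromethanesulfonimide), O=S(=O)(N(c1ccccc1)S(=O)(=O)C(F)(F)F)C(F)(F)F
Why: Kinetic deprotonation by the bulky amide at the accessible C2 methylene (not at the hindered C3a methine) and O-sulfonylation give the C2=C3 enol triflate regioselectively and leave C3a untouched.

Step 18
Reactants: 23 enol triflate
Product: 24 silyl ether of the target
Conditions: Pd(PPh3)4 (5 mol%), MeZnCl, LiCl, THF, rt→45 °C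
Reagents that add atoms: methylzinc chloride, C[Zn]Cl
Why: Negishi coupling of the alkenyl triflate with MeZnCl installs the C3 methyl group on the trisubstituted alkene and tolerates the tertiary acetate.

Step 19
Reactants: 24 silyl ether
Product: 25 target
Conditions: HF·pyridine, pyridine/THF, 0 °C→rt
Reagents that add atoms: none
Why: Buffered fluoride cleaves the silyl ether (desilylation) without affecting the tertiary acetate or the two alkenes and releases the target.

Compound list
1 | (S)-(+)-linalool, (3S)-3,7-dimethylocta-1,6-dien-3-ol | C=C[C@@](C)(O)CCC=C(C)C | starting material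
2 | (3S)-5-[(2S)-3,3-dimethyloxiran-2-yl]-3-methylpent-1-en-3-ol | C=C[C@@](C)(O)CC[C@@H]1OC1(C)C | intermediate
3 | 2-[(2R,5S)-5-ethenyl-5-methyloxolan-2-yl]propan-2-ol | C=C[C@]1(C)CC[C@H](C(C)(C)O)O1 | intermediate
4 | 1-[(2S,5R)-5-(2-hydroxypropan-2-yl)-2-methyloxolan-2-yl]ethan-1-one | CC(=O)[C@]1(C)CC[C@H](C(C)(C)O)O1 | intermediate
5 | 1-[(2S,5R)-5-(2-hydroxypropan-2-yl)-2-methyloxolan-2-yl]ethenyl trifluoromethanesulfonate | C=C(OS(=O)(=O)C(F)(F)F)[C@]1(C)CC[C@H](C(C)(C)O)O1 | intermediate
6 | (2R)-2-(prop-2-en-1-yl)oxirane | C=CC[C@@H]1CO1 | starting material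
7 | 9-{3-[(2R)-oxiran-2-yl]propyl}-9-borabicyclo[3.3.1]nonane | C1CC2CCCC(C1)B2CCC[C@@H]1CO1 | intermediate
8 | 2-[(2S,5R)-5-(2-hydroxypropan-2-yl)-2-methyloxolan-2-yl]-6-[(2R)-oxiran-2-yl]hex-1-en-3-one | C=C([C@]1(C)CC[C@H](C(C)(C)O)O1)C(=O)CCC[C@@H]1CO1 | intermediate
9 | 2-[(2R,5S)-5-methyl-5-{(3Z)-6-[(2R)-oxiran-2-yl]-3-(triethylsilyloxy)hexa-1,3-dien-2-yl}oxolan-2-yl]propan-2-ol | C=C([C@]1(C)CC[C@H](C(C)(C)O)O1)/C(O[Si](CC)(CC)CC)=C/CC[C@@H]1CO1 | intermediate
10 | (1R,2R,5R,6R)-6-{1-[(2S,5R)-5-(2-hydroxypropan-2-yl)-2-methyloxolan-2-yl]ethenyl}-6-(triethylsilyloxy)bicyclo[3.1.0]hexan-2-ol | O[C@@H]1CC[C@@H]2[C@H]1[C@@]2(O[Si](CC)(CC)CC)C(=C)[C@]3(C)CC[C@H](C(C)(C)O)O3 | intermediate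
11 | (1S,5R,6R)-6-{1-[(2S,5R)-5-(2-hydroxypropan-2-yl)-2-methyloxolan-2-yl]ethenyl}-6-(triethylsilyloxy)bicyclo[3.1.0]hexan-2-one | O=C1CC[C@@H]2[C@H]1[C@@]2(O[Si](CC)(CC)CC)C(=C)[C@]3(C)CC[C@H](C(C)(C)O)O3 | intermediate
12 | (1R,2S,5R,6R)-6-{1-[(2S,5R)-5-(2-hydroxypropan-2-yl)-2-methyloxolan-2-yl]ethenyl}-6-(triethylsilyloxy)bicyclo[3.1.0]hexan-2-ol | O[C@H]1CC[C@@H]2[C@H]1[C@@]2(O[Si](CC)(CC)CC)C(=C)[C@]3(C)CC[C@H](C(C)(C)O)O3 | intermediate
13 | 2-[(2R,5S)-5-{1-[(1R,2S,5R,6R)-2,6-bis(triethylsilyloxy)bicyclo[3.1.0]hexan-6-yl]ethenyl}-5-methyloxolan-2-yl]propan-2-ol | CC[Si](CC)(CC)O[C@H]1CC[C@@H]2[C@H]1[C@@]2(O[Si](CC)(CC)CC)C(=C)[C@]3(C)CC[C@H](C(C)(C)O)O3 | intermediate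
14 | propa-1,2-diene (allene) | C=C=C | starting material
15 | 2-[(2R,5S)-5-[(3S,3aR,8aR)-8-methylidene-3,4-bis(triethylsilyloxy)-1,2,3,3a,6,7,8,8a-octahydroazulen-5-yl]-5-methyloxolan-2-yl]propan-2-ol (cis-fused) | C=C1CCC([C@]3(C)CC[C@H](C(C)(C)O)O3)=C(O[Si](CC)(CC)CC)[C@H]2[C@@H](O[Si](CC)(CC)CC)CC[C@@H]12 | intermediate
16 | (3S,3aR,8aR)-5-[(2S,5R)-5-(2-hydroxypropan-2-yl)-2-methyloxolan-2-yl]-8-methylidene-3-(triethylsilyloxy)-2,3,3a,5,6,7,8,8a-octahydroazulen-4(1H)-one (cis-fused, C5 not yet settled) | C=C1CCC([C@]3(C)CC[C@H](C(C)(C)O)O3)C(=O)[C@H]2[C@@H](O[Si](CC)(CC)CC)CC[C@@H]12 | intermediate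
17 | (3S,3aS,5S,8aR)-5-[(2S,5R)-5-(2-hydroxypropan-2-yl)-2-methyloxolan-2-yl]-8-methylidene-3-(triethylsilyloxy)-2,3,3a,5,6,7,8,8a-octahydroazulen-4(1H)-one (trans-fused) | C=C1CC[C@@H]([C@]3(C)CC[C@H](C(C)(C)O)O3)C(=O)[C@@H]2[C@@H](O[Si](CC)(CC)CC)CC[C@@H]12 | intermediate
18 | 2-[(2R,5S)-5-[(3S,3aS,5S,8aR)-8-methylidene-4-oxo-3-(triethylsilyloxy)decahydroazulen-5-yl]-5-methyloxolan-2-yl]propan-2-yl acetate | C=C1CC[C@@H]([C@]3(C)CC[C@H](C(C)(C)OC(C)=O)O3)C(=O)[C@@H]2[C@@H](O[Si](CC)(CC)CC)CC[C@@H]12 | intermediate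
19 | 2-[(2R,5S)-5-[(3S,3aR,4S,5R,8aR)-4-hydroxy-8-methylidene-3-(triethylsilyloxy)decahydroazulen-5-yl]-5-methyloxolan-2-yl]propan-2-yl acetate | C=C1CC[C@@H]([C@]3(C)CC[C@H](C(C)(C)OC(C)=O)O3)[C@@H](O)[C@@H]2[C@@H](O[Si](CC)(CC)CC)CC[C@@H]12 | intermediate
20 | 2-[(2R,5S)-5-[(3S,3aS,4S,5R,8aR)-4-(tert-butyldimethylsilyloxy)-8-methylidene-3-(triethylsilyloxy)decahydroazulen-5-yl]-5-methyloxolan-2-yl]propan-2-yl acetate | C=C1CC[C@@H]([C@]3(C)CC[C@H](C(C)(C)OC(C)=O)O3)[C@@H](O[Si](C)(C)C(C)(C)C)[C@@H]2[C@@H](O[Si](CC)(CC)CC)CC[C@@H]12 | intermediate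
21 | 2-[(2R,5S)-5-[(3S,3aS,4S,5R,8aR)-4-(tert-butyldimethylsilyloxy)-3-hydroxy-8-methylidenedecahydroazulen-5-yl]-5-methyloxolan-2-yl]propan-2-yl acetate | C=C1CC[C@@H]([C@]3(C)CC[C@H](C(C)(C)OC(C)=O)O3)[C@@H](O[Si](C)(C)C(C)(C)C)[C@@H]2[C@@H](O)CC[C@@H]12 | intermediate
22 | 2-[(2R,5S)-5-[(3aR,4R,5R,8aR)-4-(tert-butyldimethylsilyloxy)-8-methylidene-3-oxodecahydroazulen-5-yl]-5-methyloxolan-2-yl]propan-2-yl acetate | C=C1CC[C@@H]([C@]3(C)CC[C@H](C(C)(C)OC(C)=O)O3)[C@@H](O[Si](C)(C)C(C)(C)C)[C@@H]2C(=O)CC[C@@H]12 | intermediate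
23 | (3aR,4R,5R,8aR)-5-[(2S,5R)-5-(2-acetoxypropan-2-yl)-2-methyloxolan-2-yl]-4-(tert-butyldimethylsilyloxy)-8-methylidene-1,3a,4,5,6,7,8,8a-octahydroazulen-3-yl trifluoromethanesulfonate | C=C1CC[C@@H]([C@]3(C)CC[C@H](C(C)(C)OC(C)=O)O3)[C@@H](O[Si](C)(C)C(C)(C)C)[C@@H]2C(OS(=O)(=O)C(F)(F)F)=CC[C@@H]12 | intermediate
24 | 2-[(2R,5S)-5-[(3aS,4S,5R,8aR)-4-(tert-butyldimethylsilyloxy)-3-methyl-8-methylidene-1,3a,4,5,6,7,8,8a-octahydroazulen-5-yl]-5-methyloxolan-2-yl]propan-2-yl acetate | C=C1CC[C@@H]([C@]3(C)CC[C@H](C(C)(C)OC(C)=O)O3)[C@@H](O[Si](C)(C)C(C)(C)C)[C@@H]2C(C)=CC[C@@H]12 | intermediate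
25 | 2-[(2R,5S)-5-[(3aS,4S,5R,8aR)-4-hydroxy-3-methyl-8-methylidene-1,3a,4,5,6,7,8,8a-octahydroazulen-5-yl]-5-methyloxolan-2-yl]propan-2-yl acetate | C=C1CC[C@@H]([C@]2(C)CC[C@H](C(C)(C)OC(C)=O)O2)[C@@H](O)[C@@H]2C(C)=CC[C@@H]12 | target

Total step count: 19. Longest linear sequence: 19 steps from 1 (compound 6 is used as purchased).

Steps most likely to fail

First, step 10. Rhodium may be sequestered by oxidative coupling of two allene molecules, the rhodacycle may open the C4–C3a instead of the C4–C8a bond, or it may lose a β-hydrogen before insertion. The fallback replaces allene by an alkyne that cannot couple in that way. It sets out from 13: the same rhodium catalyst with 2-ethynyl-4,4,5,5-tetramethyl-1,3,2-dioxaborolane should give the 8-boryl cycloadduct F1, the substituted alkyne carbon ending on C8a, away from the first-formed C6–C7 bond. Oxidation with anhydrous Me3NO and a neutral work-up should give the 8-oxo enol ether F2 with the C4 enol ether still in place. Wittig methylenation (Ph3P=CH2, THF, −78→0 °C, kept cold to protect the α-centre C8a) comes back to 15.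

Second, step 11. The thermodynamic preference for the trans ring fusion may be too small, C5 may drift during the equilibration, or the C3 silyloxy group may be lost by β-elimination from the C3a enolate. The fallback moves the inversion to a later carbonyl. It sets out from 16, obtained by stopping the methanolysis at 0 °C, and runs the operations of steps 12 to 16 in the cis-fused series: acetylation to the cis-fused keto acetate F3, hydride reduction to the cis-fused C4 alcohol F4 (both β substituents now guide the hydride to the same face), silylation to the cis-fused silyl ether F5, methanolysis to the cis-fused C3 alcohol F6 and oxidation to the cis-fused cyclopentanone F7. In F7 only C3a is an enolizable stereocentre, and equilibration with DBU in toluene comes back to 22.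

Third, step 6. The lithiated epoxide may rearrange by 1,2-hydride shift, add the lithium amide, or be protonated before it reaches the enol ether. The fallback uses a rhodium carbenoid instead and sets out from 5. Carbonylative coupling with the 9-BBN adduct of methyl but-3-enoate should give the keto ester F8, and LiOH the keto acid F9. LiN(SiMe3)2/Et3SiCl followed by a mild aqueous work-up should give the dienol silyl ether acid F10. Isobutyl chloroformate/N-methylmorpholine and then CH2N2 should give the diazoketone F11. Rh2(OAc)4 (or a chiral dirhodium carboxylate) should close the cyclopropane and come back to 11 directly; here the absolute configuration rests on the catalyst, and the cyclopropane diastereomer is removed by chromatography.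

Further compounds
F1 | step 10 | 2-[(2R,5S)-5-[(3S,3aR,8aR)-8-(4,4,5,5-tetramethyl-1,3,2-dioxaborolan-2-yl)-3,4-bis(triethylsilyloxy)-1,2,3,3a,6,8a-hexahydroazulen-5-yl]-5-methyloxolan-2-yl]propan-2-ol | CC1(C)OB(OC1(C)C)C1=CCC([C@]3(C)CC[C@H](C(C)(C)O)O3)=C(O[Si](CC)(CC)CC)[C@H]2[C@@H](O[Si](CC)(CC)CC)CC[C@@H]12
F2 | step 10 | 2-[(2R,5S)-5-[(3S,3aR,8aR)-8-oxo-3,4-bis(triethylsilyloxy)-1,2,3,3a,6,7,8,8a-octahydroazulen-5-yl]-5-methyloxolan-2-yl]propan-2-ol | O=C1CCC([C@]3(C)CC[C@H](C(C)(C)O)O3)=C(O[Si](CC)(CC)CC)[C@H]2[C@@H](O[Si](CC)(CC)CC)CC[C@@H]12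
F3 | step 11 | cis-fused 3a-epimer of 18 | C=C1CC[C@@H]([C@]3(C)CC[C@H](C(C)(C)OC(C)=O)O3)C(=O)[C@H]2[C@@H](O[Si](CC)(CC)CC)CC[C@@H]12
F4 | step 11 | cis-fused 3a-epimer of 19 | C=C1CC[C@@H]([C@]3(C)CC[C@H](C(C)(C)OC(C)=O)O3)[C@@H](O)[C@H]2[C@@H](O[Si](CC)(CC)CC)CC[C@@H]12
F5 | step 11 | cis-fused 3a-epimer of 20 | C=C1CC[C@@H]([C@]3(C)CC[C@H](C(C)(C)OC(C)=O)O3)[C@@H](O[Si](C)(C)C(C)(C)C)[C@H]2[C@@H](O[Si](CC)(CC)CC)CC[C@@H]12
F6 | step 11 | cis-fused 3a-epimer of 21 | C=C1CC[C@@H]([C@]3(C)CC[C@H](C(C)(C)OC(C)=O)O3)[C@@H](O[Si](C)(C)C(C)(C)C)[C@H]2[C@@H](O)CC[C@@H]12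
F7 | step 11 | cis-fused 3a-epimer of 22 | C=C1CC[C@@H]([C@]3(C)CC[C@H](C(C)(C)OC(C)=O)O3)[C@@H](O[Si](C)(C)C(C)(C)C)[C@H]2C(=O)CC[C@@H]12
F8 | step 6 | methyl 6-[(2S,5R)-5-(2-hydroxypropan-2-yl)-2-methyloxolan-2-yl]-5-oxohept-6-enoate | C=C([C@]1(C)CC[C@H](C(C)(C)O)O1)C(=O)CCCC(=O)OC
F9 | step 6 | 6-[(2S,5R)-5-(2-hydroxypropan-2-yl)-2-methyloxolan-2-yl]-5-oxohept-6-enoic acid | C=C([C@]1(C)CC[C@H](C(C)(C)O)O1)C(=O)CCCC(=O)O
F10 | step 6 | (4Z)-6-[(2S,5R)-5-(2-hydroxypropan-2-yl)-2-methyloxolan-2-yl]-5-(triethylsilyloxy)hepta-4,6-dienoic acid | C=C([C@]1(C)CC[C@H](C(C)(C)O)O1)/C(O[Si](CC)(CC)CC)=C/CCC(=O)O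
F11 | step 6 | (5Z)-1-diazo-7-[(2S,5R)-5-(2-hydroxypropan-2-yl)-2-methyloxolan-2-yl]-6-(triethylsilyloxy)octa-5,7-dien-2-one | C=C([C@]1(C)CC[C@H](C(C)(C)O)O1)/C(O[Si](CC)(CC)CC)=C/CCC(=O)C=[N+]=[N-]
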